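Subtract first. In theta and epsilon a single-handed catalyst and the partner act on a racemate of left-handed and right-handed substrate, so I compared the two product columns of the earlier runs.

| setting | north | south-west | theta | epsilon |
|---|---|---|---|---|
| left-handed substrate | 0.80 M | 0.80 M | 0.80 M | 0.80 M |
| right-handed substrate | 0.80 M | 0.80 M | 0.80 M | 0.80 M |
| partner | 1.6 equiv | 2.6 equiv | 1.10 equiv | 2.20 equiv |
| catalyst | 0.053 mol% | 0.053 mol% | 0.053 mol% | 0.053 mol% |
| remark | run made earlier | run made earlier |  |  |
| time |  |  | 50 min | 50 min |

| run | time / min | left-handed product / % | right-handed product / % |
|---|---|---|---|
| north | 2.00 | 28.4 | 28.0 |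
| north | 5.00 | 32.5 | 32.2 |
| north | 10.0 | 33.0 | 33.2 |
| north | 15.0 | 32.9 | 33.5 |
| north | 20.0 | 32.7 | 33.7 |
| north | 30.0 | 32.9 | 33.0 |
| north | 40.0 | 33.7 | 33.0 |
| south-west | 5.00 | 43.2 | 43.6 |
| south-west | 10.0 | 45.0 | 45.2 |
| south-west | 15.0 | 45.2 | 45.3 |
| south-west | 20.0 | 46.6 | 45.9 |
| south-west | 25.0 | 46.0 | 45.6 |
| south-west | 30.0 | 46.3 | 46.5 |
| south-west | 40.0 | 46.0 | 46.3 |

(each reading ± 0.3 percentage points)

- catalyst is single-handed; left-handed substrate and right-handed substrate are mirror images of each other, charged as a racemate, each of them at the stated concentration
- an excess is the difference of the two amounts in percent of their sum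
- an excess is below zero if the other one leads

- the winner by excess of left-handed product over right-handed product in the product; "neither" if no more than 2 percentage points parts them (theta / epsilon / neither)
- excess of left-handed product over right-handed product in the product at the end, theta
- excess of left-handed product over right-handed product in the product at the end, epsilon

I read the north table column against column. At 2.00 min the left-handed product stood at 28.4 % and the right-handed product at 28.0 %, a gap of 0.4 percentage points, and at 20.0 min the gap was −1 point, with the sign turned. Each reading carries 0.3 points, so a gap between two carries more, and I named this the pair scatter, the scatter of one reading times the root of two, 0.42 points. Dividing it by the fraction of the charge found as product gives the scatter of one excess.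

In the first north row the excess read 0.709 %, with a scatter of 0.752 %. In the first south-west row it read −0.461 %, with a scatter of 0.489 %. Neither first row showed an excess beyond its scatter, which does not show that the products started level, so zero for theta and epsilon was only my estimate from these two runs, with that scatter on it.

For theta I scaled the north plateau by the partner charged, which gave a product fraction of 45.3 %, so one excess reading there would carry 0.927 %, still inside the margin of 2 points.

The forecast said neither, with 0 % for theta and 0 % for epsilon: “Mirror-image products have identical free energy, so a single-handed catalyst cannot bias an equilibrium”. My zero came from the gaps, its zero from that argument.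

The flasks gave neither, with 0 % in theta and 0 % in epsilon.

    partner + catalyst + left-handed substrate → catalyst + left-handed product (k = 44.0 M⁻² s⁻¹)
    partner + catalyst + right-handed substrate → catalyst + right-handed product (k = 22.0 M⁻² s⁻¹)
    left-handed product ⇌ right-handed product (k = 0.0130 s⁻¹)
    partner → decomposed reagent (k = 0.00200 s⁻¹)
    2 partner → self-condensation product (k = 6.30 × 10⁻⁴ M⁻¹ s⁻¹)

At 50.0 min theta held 20.5 % of left-handed substrate against 32.0 % of right-handed substrate, yet its products stood level, and the forward half-life of left-handed product turning into right-handed product, 0.89 min, was shorter than the 50 min. The pair scatter makes one excess reading in theta good to 0.892 %. The neighbour of theta with 0.021 mol% of catalyst gave 0 %, and there one reading is good to 1.06 %.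

(The numbers in the tables come from a simulation with made-up constants, and the scatter is random.)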